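Rates first.

| flask | starting material | first nucleophile | second nucleophile | remark | time |
|---|---|---|---|---|---|
| south | 0.053 M | 0.072 M | 0.0556 M | run made earlier |  |
| flask | 0.053 M | 0.0477 M | 0.0556 M |  | 50 min |

south run (percent of the starting material charged)

| time / min | target / % | starting material / % |
|---|---|---|
| 0.833 | 19.8 | 59.1 |
| 1.50 | 29.9 | 38.2 |
| 3.00 | 38.4 | 16.1 |
| 5.00 | 38.3 | 3.3 |
| 10.0 | 28.1 | 1.3 |

(scatter of a reading: 1 percentage point)

1. the best time, 50 min at the latest, for target
2. the amount of target, in percent of the starting material charged, at that time
3. earliest time at which at least nineteen twentieths of that best amount are there, in min
4. latest time at which they still are, in min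



In the south run the readings put the loss of starting material at 0.642 /min over the first 1.50 min and at 0.682 /min over the first 5.00 min, so these readings showed no slowing of that loss. I assumed a slow first step, the rate-limiting step, feeding an intermediate for which the two nucleophiles compete. The first two south readings put 0.484 and 0.484 of the lost material into target, so I replaced that curve by one mean share; each reading carries a scatter of 1 percentage point.

I therefore reckoned that target in the south run began at 0.311 /min of the charge. In my reckoning two things slow that rate: starting material fades, and target itself goes on at 0.0619 /min, read from the last two readings. Together, for this pair of rates, they give the south run a reckoned peak at 4.03 min of 0.779 times the share.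

I carried one quantity, 0.724: the selectivity factor, meaning the odds of target against the rest of the lost material, divided by the ratio of first to second nucleophile charged. For the new flask I reckoned odds of 0.621 and a share of 0.383, so I put the start of target at 0.246 /min of the charge. With the same two slowings, I expected 29.8 % at 4.03 min.

The forecast, which said “Only one run and an assumed mechanism support this”, gave 35 % at 4.2 min, with the window from 2.8 min to 6.3 min.

The flask gave 33.1 % at 3.81 min, with the window from 2.67 min to 5.40 min, so my height stood lower and my time later.

    target ⇌ isomer of the product (K = 4.20, k = 0.00168 /s)
    second nucleophile + intermediate → other capture product (k = 756 /M/s)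
    second nucleophile ⇌ dormant form (K = 1.20, k = 0.00814 /s)
    first nucleophile + intermediate → target (k = 461 /M/s)
    starting material ⇌ intermediate (K = 0.0120, k = 0.0108 /s)

For a neighbouring flask charged with 0.12 M of first nucleophile and the same second nucleophile, the factor 0.724 gives odds of 1.56 and a share of 0.610. Multiplied by 0.779, that makes a reckoned height of 47.5 %. That neighbouring flask's best amount of target was 48.0 %.

All runs were computed on assumed constants; the scatter is artificial.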